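**Strategy.** Ring A is assembled rather than functionalised. Its contiguous pattern (C1' acyl, C2' methoxy, C3' prenyl, C4' hydroxy, with C5' and C6' unsubstituted) is mapped onto a four-carbon ketene-acetal diene (C2'–C5') and a terminal ynone (C1', C6'). A single Diels–Alder addition followed by loss of methanol forms the C1'–C2' and C5'–C6' bonds, closes and aromatises ring A, and settles both the 2'-OMe/4'-OH differentiation and the crowded C3' prenyl group by connectivity. The precursors are a 1,1-dimethoxy-2-prenyl-3-silyloxybutadiene and an ethynyl ketone already carrying ring B and the 1,3-diketone masked as its β-methoxy enone. Desilylation and enol-ether hydrolysis complete the synthesis.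

Key step: step 8

Remark: the target has no stereocentre, so there is nothing to control; it is drawn as the diketo tautomer of a β-diketone that will exist largely as its enol, and the enol-ether geometry of the intermediates is immaterial because that carbon ends as a carbonyl group.

**Route**

Step 1
Reactants: 1 6-methylhept-5-en-2-one
Product: 3 3-[bis(methylsulfanyl)methylidene]-6-methylhept-5-en-2-one, via disodium ene-dithiolate 2 (not isolated)
Conditions: NaOt-Bu (2.1 equiv), CS2 (1.1 equiv), THF, 0 °C → rt; then MeI (2.2 equiv), 0 °C → rt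
Reagents that add atoms: carbon disulfide, S=C=S; iodomethane, CI
Why: α-Oxo ketene dithioacetal synthesis (enolate dithiocarboxylation, then double S-methylation), in which the reversible CS2 addition under equilibrating alkoxide conditions should settle on the more substituted C3 methylene and not on the C1 methyl, as is usual for alkyl methyl ketones under thermodynamic control, while the trisubstituted alkene is inert.

Step 2
Reactants: 3 3-[bis(methylsulfanyl)methylidene]-6-methylhept-5-en-2-one
Product: 5 3-(dimethoxymethylidene)-6-methylhept-5-en-2-one, via O,S-ketene acetal 4 (not isolated)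
Conditions: NaOMe (5 equiv), MeOH, reflux; non-acidic work-up (Et2O, cold aq. NaHCO3), Kugelrohr distillation
Reagents that add atoms: sodium methoxide, [Na+].[O-]C; methanol (solvent in exchange with it), CO
Why: Nucleophilic vinylic substitution by addition–elimination on a push–pull alkene, in which methoxide adds to the β-carbon and thiolate, the better leaving group, is expelled twice, the second exchange being driven by the excess of methoxide and by the stronger C–O bonds of the vinylogous carbonate that forms.

Step 3
Reactants: 5 3-(dimethoxymethylidene)-6-methylhept-5-en-2-one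
Product: 7 1,1-dimethoxy-2-(3-methylbut-2-en-1-yl)-3-(trimethylsilyloxy)buta-1,3-diene, via lithium dienolate 6 (not isolated)
Conditions: LDA (1.1 equiv), THF, −78 °C; then TMSCl (1.2 equiv), −78 °C → rt; pentane, filtration, concentration; used at once in step 8
Reagents that add atoms: chlorotrimethylsilane, C[Si](C)(C)Cl
Why: Kinetic enolisation and O-silylation (silyl enol ether formation) at the only enolisable position, the acetyl methyl group, since C3 is fully substituted; the water-free work-up protects the acid-labile ketene acetal.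

Step 4
Reactants: 8 methyl 3-(4-hydroxyphenyl)-3-oxopropanoate
Product: 9 methyl (E)-3-(4-hydroxyphenyl)-3-methoxyprop-2-enoate
Conditions: HC(OMe)3 (3 equiv), conc. H2SO4 (cat.), MeOH, 50 °C; NaHCO3 quench
Reagents that add atoms: trimethyl orthoformate, COC(OC)OC; methanol, CO
Why: Acid-catalysed enol etherification of a β-keto ester (ketalisation and loss of methanol, the orthoformate serving as methoxy source and water scavenger), which should give mainly the E isomer under thermodynamic control; the methyl ester excludes ester scrambling in methanol and the phenol is not alkylated.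

Step 5
Reactants: 9 methyl (E)-3-(4-hydroxyphenyl)-3-methoxyprop-2-enoate
Product: 10 methyl (E)-3-[4-(tert-butyldimethylsilyloxy)phenyl]-3-methoxyprop-2-enoate
Conditions: TBSCl (1.2 equiv), imidazole (2 equiv), DMF, rt
Reagents that add atoms: tert-butyldimethylsilyl chloride, CC(C)(C)[Si](C)(C)Cl
Why: Standard imidazole-mediated silylation of a phenol, which removes the acidic proton that would otherwise quench the Grignard reagents and, later, the proton-sensitive diene.

Step 6
Reactants: 10 methyl (E)-3-[4-(tert-butyldimethylsilyloxy)phenyl]-3-methoxyprop-2-enoate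
Product: 11 (E)-3-[4-(tert-butyldimethylsilyloxy)phenyl]-N,3-dimethoxy-N-methylprop-2-enamide
Conditions: MeNH(OMe)·HCl (1.5 equiv), i-PrMgCl (3 equiv), THF, −20 → 0 °C; sat. aq. NH4Cl
Reagents that add atoms: N,O-dimethylhydroxylamine hydrochloride, CNOC.Cl
Why: Weinreb amide synthesis by aminolysis of the ester with the chloromagnesium amide formed in the flask, where 1,2-attack at the ester should outrun conjugate displacement at the hindered, aryl-substituted β-carbon and the aryl silyl ether tolerates the low temperature.

Step 7
Reactants: 11 (E)-3-[4-(tert-butyldimethylsilyloxy)phenyl]-N,3-dimethoxy-N-methylprop-2-enamide; 12 ethynylmagnesium bromide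
Product: 14 (E)-1-[4-(tert-butyldimethylsilyloxy)phenyl]-1-methoxypent-1-en-4-yn-3-one, via magnesium hemiaminal chelate 13 (not isolated)
Conditions: HC≡CMgBr (0.5 M in THF, 2 equiv), THF, −20 → 0 °C; inverse quench into cold 0.5 M aq. HCl/Et2O, rapid extraction
Reagents that add atoms: ethynylmagnesium bromide, C#C[Mg]Br
Why: Weinreb ketone synthesis, in which the stable five-membered magnesium chelate blocks over-addition and releases the terminal ynone only on quenching, while the cold inverse acidic quench protonates the liberated N,O-dimethylhydroxylamine before it can add to the ynone and is too brief to hydrolyse the enol ether.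

Step 8
Reactants: 7 1,1-dimethoxy-2-(3-methylbut-2-en-1-yl)-3-(trimethylsilyloxy)buta-1,3-diene; 14 (E)-1-[4-(tert-butyldimethylsilyloxy)phenyl]-1-methoxypent-1-en-4-yn-3-one
Product: 17 (E)-3-[4-(tert-butyldimethylsilyloxy)phenyl]-1-[4-hydroxy-2-methoxy-3-(3-methylbut-2-en-1-yl)phenyl]-3-methoxyprop-2-en-1-one, via cyclohexadiene ketal cycloadduct 15 (not isolated), via aryl trimethylsilyl ether 16 (not isolated)
Conditions: 7 (1.5 equiv), PhMe, rt → 80 °C; then MeOH, citric acid (cat.), rt
Reagents that add atoms: none
Why: The diene CH2 terminus, made nucleophilic by the 3-silyloxy and 1,1-dimethoxy donors, bonds to the terminal (β) carbon of the ynone while the ketene-acetal carbon bonds to the α-carbon, in a thermal, concerted but strongly asynchronous [4+2] cycloaddition of normal electron demand. The closest known reaction type is the Diels–Alder addition with aromatising elimination of 1,1-dialkoxy-3-silyloxybuta-1,3-dienes and acetylenic ketones or esters, which gives resorcinol monoethers. Ring A closes as a six-membered carbocycle in an intermolecular [4+2] mode, both new bonds (C5'–C6' and C1'–C2') coming from the one cycloaddition; the 1,4-cyclohexadiene ketal 15 then aromatises by 1,4-elimination of methanol (one methoxy from C2', one hydrogen from C5'), and methanolysis of 16 frees the 4'-phenol. No stereocentre is formed. The step needs regioselectivity (acyl group beside the acetal carbon) and chemoselectivity for the alkyne over the methoxy enone; the first is secured by the matched polarisation of the partners, the second by the terminal, unhindered, more electron-poor triple bond, the trisubstituted enone being deactivated by its β-methoxy donor.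

Step 9
Reactants: 17 (E)-3-[4-(tert-butyldimethylsilyloxy)phenyl]-1-[4-hydroxy-2-methoxy-3-(3-methylbut-2-en-1-yl)phenyl]-3-methoxyprop-2-en-1-one
Product: 19 1-[4-hydroxy-2-methoxy-3-(3-methylbut-2-en-1-yl)phenyl]-3-(4-hydroxyphenyl)propane-1,3-dione, via bisphenol methoxy enone 18 (not isolated)
Conditions: TBAF (2.2 equiv), THF, 0 °C; then 1 M aq. HCl, rt
Reagents that add atoms: water, O
Why: Fluoride cleaves the aryl silyl ether and dilute aqueous acid then hydrolyses the vinylogous ester (protonation at the α-carbon, addition of water, loss of methanol) to the 1,3-diketone; acid this dilute at room temperature should not cyclise the ortho-prenylphenol to a chroman.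

**Compound list**

1 | 6-methylhept-5-en-2-one | CC(=O)CCC=C(C)C | starting material
2 | disodium 2-acetyl-5-methylhexa-1,4-diene-1,1-bis(thiolate) | CC(=O)C(CC=C(C)C)=C([S-])[S-].[Na+].[Na+] | intermediate (not isolated)
3 | 3-[bis(methylsulfanyl)methylidene]-6-methylhept-5-en-2-one | CC(=O)C(CC=C(C)C)=C(SC)SC | intermediate
4 | 3-[methoxy(methylsulfanyl)methylidene]-6-methylhept-5-en-2-one (mixture of double-bond isomers) | CC(=O)C(CC=C(C)C)=C(OC)SC | intermediate (not isolated)
5 | 3-(dimethoxymethylidene)-6-methylhept-5-en-2-one | CC(=O)C(CC=C(C)C)=C(OC)OC | intermediate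
6 | lithium 3-(dimethoxymethylidene)-6-methylhepta-1,5-dien-2-olate | [Li+].[O-]C(=C)C(CC=C(C)C)=C(OC)OC | intermediate (not isolated)
7 | 1,1-dimethoxy-2-(3-methylbut-2-en-1-yl)-3-(trimethylsilyloxy)buta-1,3-diene | C=C(O[Si](C)(C)C)C(CC=C(C)C)=C(OC)OC | intermediate
8 | methyl 3-(4-hydroxyphenyl)-3-oxopropanoate | COC(=O)CC(=O)c1ccc(O)cc1 | starting material
9 | methyl (E)-3-(4-hydroxyphenyl)-3-methoxyprop-2-enoate | COC(=O)/C=C(/OC)c1ccc(O)cc1 | intermediate
10 | methyl (E)-3-[4-(tert-butyldimethylsilyloxy)phenyl]-3-methoxyprop-2-enoate | COC(=O)/C=C(/OC)c1ccc(O[Si](C)(C)C(C)(C)C)cc1 | intermediate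
11 | (E)-3-[4-(tert-butyldimethylsilyloxy)phenyl]-N,3-dimethoxy-N-methylprop-2-enamide | CON(C)C(=O)/C=C(/OC)c1ccc(O[Si](C)(C)C(C)(C)C)cc1 | intermediate
12 | ethynylmagnesium bromide | C#C[Mg]Br | starting material
13 | bromomagnesium (E)-1-[4-(tert-butyldimethylsilyloxy)phenyl]-1-methoxy-3-[methoxy(methyl)amino]pent-1-en-4-yn-3-olate (racemic tetrahedral adduct, its centre lost on collapse) | C#CC(O[Mg]Br)(N(C)OC)/C=C(/OC)c1ccc(O[Si](C)(C)C(C)(C)C)cc1 | intermediate (not isolated)
14 | (E)-1-[4-(tert-butyldimethylsilyloxy)phenyl]-1-methoxypent-1-en-4-yn-3-one | C#CC(=O)/C=C(/OC)c1ccc(O[Si](C)(C)C(C)(C)C)cc1 | intermediate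
15 | (E)-3-[4-(tert-butyldimethylsilyloxy)phenyl]-1-[6,6-dimethoxy-5-(3-methylbut-2-en-1-yl)-4-(trimethylsilyloxy)cyclohexa-1,4-dien-1-yl]-3-methoxyprop-2-en-1-one | COC1(OC)C(CC=C(C)C)=C(O[Si](C)(C)C)CC=C1C(=O)/C=C(/OC)c2ccc(O[Si](C)(C)C(C)(C)C)cc2 | intermediate (not isolated)
16 | (E)-3-[4-(tert-butyldimethylsilyloxy)phenyl]-3-methoxy-1-[2-methoxy-3-(3-methylbut-2-en-1-yl)-4-(trimethylsilyloxy)phenyl]prop-2-en-1-one | COc1c(C(=O)/C=C(/OC)c2ccc(O[Si](C)(C)C(C)(C)C)cc2)ccc(O[Si](C)(C)C)c1CC=C(C)C | intermediate (not isolated)
17 | (E)-3-[4-(tert-butyldimethylsilyloxy)phenyl]-1-[4-hydroxy-2-methoxy-3-(3-methylbut-2-en-1-yl)phenyl]-3-methoxyprop-2-en-1-one | COc1c(C(=O)/C=C(/OC)c2ccc(O[Si](C)(C)C(C)(C)C)cc2)ccc(O)c1CC=C(C)C | intermediate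
18 | (E)-1-[4-hydroxy-2-methoxy-3-(3-methylbut-2-en-1-yl)phenyl]-3-(4-hydroxyphenyl)-3-methoxyprop-2-en-1-one (present as its tetrabutylammonium phenoxide until acidified; written in the neutral form) | COc1c(C(=O)/C=C(/OC)c2ccc(O)cc2)ccc(O)c1CC=C(C)C | intermediate (not isolated)
19 | 1-[4-hydroxy-2-methoxy-3-(3-methylbut-2-en-1-yl)phenyl]-3-(4-hydroxyphenyl)propane-1,3-dione | COc1c(C(=O)CC(=O)c2ccc(O)cc2)ccc(O)c1CC=C(C)C | target

**Count and risk**

Total step count: 9 (steps 1–3 diene, steps 4–7 ynone, steps 8–9 union and end game).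
Longest linear sequence: 6 steps (4, 5, 6, 7, 8, 9).

Steps most likely to fail:

1. Step 8. The ynone 14 may be consumed by oligomerisation or by conjugate addition without ring closure, or the diene 7 may be hydrolysed before it reacts. Fallback: ring A is closed first with a simple dienophile and the diketone is made afterwards by a crossed Claisen condensation. Setting out from 7, cycloaddition with commercial but-3-yn-2-one (PhMe, rt → 60 °C) should give the ketal cycloadduct F1, which loses methanol to the aryl trimethylsilyl ether F2. Methanolic citric acid then gives the ring-A acetophenone F3, and TBSCl/imidazole its silyl ether F4. Methyl 4-hydroxybenzoate is silylated in the same way to the ring-B ester F5. Condensation of F4 with F5 (NaH, THF, 60 °C) gives the bis-silyl diketone F6; any silyl loss at this stage is immaterial, because TBAF/AcOH (THF, 0 °C) then removes both groups and the route is rejoined at the target 19.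

2. Step 2. The second thiolate displacement may stall, or methoxide may attack the acetyl group on prolonged heating. Fallback: the exchange is stopped on purpose after one displacement and the thiolate is expelled later, in the aromatisation. Setting out from 3, one equivalent of NaOMe (MeOH, rt) gives 4, which is isolated here. LDA and then TMSCl, as in step 3, convert it through the lithium dienolate F7 into the methoxy(methylsulfanyl) diene F8. Cycloaddition with 14 (PhMe, rt → 80 °C) gives the O,S-ketal cycloadduct F9, which is aromatised with Et3N at rt so that the thiolate, the better nucleofuge in this base-induced elimination, is the group lost. This gives 16, and the methanolic desilylation of step 8 rejoins the route at 17.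

3. Step 1. Dithiocarboxylation may occur at the C1 methyl group, in part or entirely. Fallback: the C3 enolate is generated regiospecifically instead of by equilibration. Setting out from 1, TMSCl/NaI/Et3N (MeCN, rt) gives the thermodynamic silyl enol ether F10, which is purified by distillation. MeLi (THF, 0 °C) releases the lithium enolate F11. CS2 in the presence of LiHMDS (1 equiv, −78 °C) converts it into the dilithium ene-dithiolate F12, and MeI (2 equiv) then gives 3, where the route is rejoined.

**Further compounds**

F1 | step 8 | 1-[6,6-dimethoxy-5-(3-methylbut-2-en-1-yl)-4-(trimethylsilyloxy)cyclohexa-1,4-dien-1-yl]ethanone | CC(=O)C1=CCC(O[Si](C)(C)C)=C(CC=C(C)C)C1(OC)OC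
F2 | step 8 | 1-[2-methoxy-3-(3-methylbut-2-en-1-yl)-4-(trimethylsilyloxy)phenyl]ethanone | CC(=O)c1ccc(O[Si](C)(C)C)c(CC=C(C)C)c1OC
F3 | step 8 | 1-[4-hydroxy-2-methoxy-3-(3-methylbut-2-en-1-yl)phenyl]ethanone | CC(=O)c1ccc(O)c(CC=C(C)C)c1OC
F4 | step 8 | 1-[4-(tert-butyldimethylsilyloxy)-2-methoxy-3-(3-methylbut-2-en-1-yl)phenyl]ethanone | CC(=O)c1ccc(O[Si](C)(C)C(C)(C)C)c(CC=C(C)C)c1OC
F5 | step 8 | methyl 4-(tert-butyldimethylsilyloxy)benzoate | COC(=O)c1ccc(O[Si](C)(C)C(C)(C)C)cc1
F6 | step 8 | 1-[4-(tert-butyldimethylsilyloxy)-2-methoxy-3-(3-methylbut-2-en-1-yl)phenyl]-3-[4-(tert-butyldimethylsilyloxy)phenyl]propane-1,3-dione | COc1c(C(=O)CC(=O)c2ccc(O[Si](C)(C)C(C)(C)C)cc2)ccc(O[Si](C)(C)C(C)(C)C)c1CC=C(C)C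
F7 | step 2 | lithium 3-[methoxy(methylsulfanyl)methylidene]-6-methylhepta-1,5-dien-2-olate (mixture of double-bond isomers) | [Li+].[O-]C(=C)C(CC=C(C)C)=C(OC)SC
F8 | step 2 | 1-methoxy-2-(3-methylbut-2-en-1-yl)-1-(methylsulfanyl)-3-(trimethylsilyloxy)buta-1,3-diene (mixture of double-bond isomers) | C=C(O[Si](C)(C)C)C(CC=C(C)C)=C(OC)SC
F9 | step 2 | (E)-3-[4-(tert-butyldimethylsilyloxy)phenyl]-3-methoxy-1-[6-methoxy-5-(3-methylbut-2-en-1-yl)-6-(methylsulfanyl)-4-(trimethylsilyloxy)cyclohexa-1,4-dien-1-yl]prop-2-en-1-one (racemic) | COC1(SC)C(CC=C(C)C)=C(O[Si](C)(C)C)CC=C1C(=O)/C=C(/OC)c2ccc(O[Si](C)(C)C(C)(C)C)cc2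
F10 | step 1 | (Z)-trimethyl[(6-methylhepta-2,5-dien-2-yl)oxy]silane | C[Si](C)(C)O/C(C)=C\CC=C(C)C
F11 | step 1 | lithium (Z)-6-methylhepta-2,5-dien-2-olate | [Li+].[O-]/C(C)=C\CC=C(C)C
F12 | step 1 | dilithium 2-acetyl-5-methylhexa-1,4-diene-1,1-bis(thiolate) | CC(=O)C(CC=C(C)C)=C([S-])[S-].[Li+].[Li+]
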